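**Plan**

- The last disconnection opens the methoxy-enone ring C(OMe)=C(CH3)–C(=O)–C(side chain)=C(OH)–C(CH3)2 by retro-6π, retro-4π and retro-[2+2] steps. This gives cyclobutenone 6 (four ring carbons, already carrying OMe, the vinylic CH3 and the C(CH3)2 carbon) and the O-silyl ynol ether 24 (the C(side chain) and C–O carbons).
- The enabling feature is the quaternary C(CH3)2 carbon of that ring. The cyclohexadienone formed by electrocyclisation cannot tautomerise to a phenol, so a benzannulation-type cascade stops at the oxidation level and O-methyl pattern of the target.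
- Further cuts: the ynol C–O bond (acetylide oxidation), the pyranone ring at O1–C2 (Mitsunobu) and C4–C4a (Friedel–Crafts acylation), the alkyne back to the aldehyde of a phenol/enal Friedel–Crafts adduct, and the phenol oxygen (C–H borylation/oxidation of protected 2-methylresorcinol).
- Forward ring order: the benzene ring is bought, a temporary lactol ring is made in step 5 and opened in step 6, the pyranone ring is closed in step 10, and the methoxy-enone ring is closed last in step 13.
- Stereochemistry: the methine comes from a catalyst-controlled Friedel–Crafts addition (step 5). C2 comes from ethyl (R)-3-hydroxy-3-phenylpropanoate with inversion (step 8). Both centres are then carried through non-epimerising steps.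

Key step: step 13

Assumption: the target is drawn as one enol tautomer of a cyclic β-diketone; the tautomers interconvert, so the enol freed in step 14 is taken as the compound drawn (flavanone positions are numbered O1, C2, C3, C4, C4a, C5 to C8, C8a).

**Route**

Step 1
Reactants: 1 2-chloro-1,1-dimethoxyethane
Product: 3 1-methoxyprop-1-yne, via sodium methoxyacetylide 2 (not isolated)
Conditions: NaNH2 (3 equiv), liquid NH3, −33 °C; then MeI, −33 °C
Reagents that add atoms: sodium amide [Na+].[NH2-] (sodium of 2); iodomethane CI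
Why: NaNH2 removes HCl and then methanol from the chloroacetal to give sodium methoxyacetylide, which is C-methylated by iodomethane (alkoxyacetylene synthesis by double elimination followed by acetylide alkylation).

Step 2
Reactants: 4 2-methylpropanoyl chloride; 3 1-methoxyprop-1-yne
Product: 6 3-methoxy-2,4,4-trimethylcyclobut-2-en-1-one, via dimethylketene 5 (not isolated)
Conditions: Et3N, Et2O, 0 °C to reflux
Reagents that add atoms: none
Why: Et3N dehydrochlorinates 4 to dimethylketene, which undergoes the ketene–alkyne [2+2] cycloaddition with the ynol ether, the nucleophilic methyl-bearing alkyne carbon bonding to the ketene carbonyl carbon so that the methoxy group sits at C3 of the cyclobutenone.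

Step 3
Reactants: 7 2-methylbenzene-1,3-diol
Product: 8 1,3-bis(methoxymethoxy)-2-methylbenzene
Conditions: MeOCH2Cl, i-Pr2NEt, CH2Cl2, 0 °C to rt
Reagents that add atoms: chloromethyl methyl ether COCCl
Why: both phenols are alkylated by the reactive chloromethyl ether under amine base (Williamson-type acetal protection) to give base-stable ethers that are removed with acid in step 10.

Step 4
Reactants: 8 1,3-bis(methoxymethoxy)-2-methylbenzene
Product: 10 3,5-bis(methoxymethoxy)-4-methylphenol, via pinacol arylboronate 9 (not isolated)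
Conditions: [Ir(OMe)(cod)]2 (1.5 mol %), 4,4'-di-tert-butyl-2,2'-bipyridine (3 mol %), B2pin2, hexane, 80 °C; then 30% H2O2, aq. NaOH, THF, 0 °C
Reagents that add atoms: bis(pinacolato)diboron CC1(C)OB(OC1(C)C)B1OC(C)(C)C(C)(C)O1 (boron of 9); hydrogen peroxide OO (oxygen of 10)
Why: the iridium-catalysed C–H borylation is sterically governed and takes the only ring hydrogen without an ortho substituent (para to the methyl group), and the arylboronate is oxidised in the same flask to the phenol (C–H borylation/oxidation).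

Step 5
Reactants: 10 3,5-bis(methoxymethoxy)-4-methylphenol; 11 (E)-4-methylpent-2-enal
Product: 12 (4R)-5,7-bis(methoxymethoxy)-6-methyl-4-(propan-2-yl)-3,4-dihydro-2H-chromen-2-ol (mixture of anomers)
Conditions: (R)-2-[diphenyl(trimethylsilyloxy)methyl]pyrrolidine (20 mol %), PhCO2H (20 mol %), CH2Cl2, 0 °C
Reagents that add atoms: none
Why: the E-iminium ion of 11 is attacked by an ortho carbon of the electron-rich phenol (the two ortho positions are equivalent) on the face not shielded by the CPh2(OSiMe3) group, the Si face of C3 with the R catalyst, which sets the R methine, and the aldehyde is trapped by the phenol as the lactol (iminium-catalysed Friedel–Crafts alkylation/hemiacetalisation).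

Step 6
Reactants: 12 (4R)-5,7-bis(methoxymethoxy)-6-methyl-4-(propan-2-yl)-3,4-dihydro-2H-chromen-2-ol
Product: 13 3,5-bis(methoxymethoxy)-4-methyl-2-[(3S)-4-methyl-1-(trifluoromethylsulfonyloxy)pent-1-en-3-yl]phenyl trifluoromethanesulfonate (E/Z mixture)
Conditions: KN(SiMe3)2 (2.3 equiv), PhNTf2 (2.3 equiv), THF, −78 to 0 °C
Reagents that add atoms: N-phenylbis(trifluoromethanesulfonimide) O=S(=O)(N(c1ccccc1)S(=O)(=O)C(F)(F)F)C(F)(F)F
Why: the potassium lactolate opens to the phenoxide aldehyde, the second equivalent of base enolises the aldehyde, and both oxygen anions are sulfonylated (enolate and phenoxide O-triflation), while the β-stereocentre carries no acidic hydrogen and is untouched.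

Step 7
Reactants: 13 3,5-bis(methoxymethoxy)-4-methyl-2-[(3S)-4-methyl-1-(trifluoromethylsulfonyloxy)pent-1-en-3-yl]phenyl trifluoromethanesulfonate
Product: 15 3,5-bis(methoxymethoxy)-4-methyl-2-[(3S)-4-methylpent-1-yn-3-yl]phenol, via alkynyl aryl triflate 14 (not isolated)
Conditions: KN(SiMe3)2 (3 equiv), THF, −78 to −20 °C; then aq. Et4NOH, 1,4-dioxane, rt
Reagents that add atoms: none
Why: the amide base eliminates triflate from the enol triflate (anti E2 from the Z isomer, α-deprotonation and 1,2-hydrogen shift of the Fritsch–Buttenberg–Wiechell type from the E isomer) and holds the alkyne as its acetylide, which protects the propargylic centre, after which hydroxide cleaves the aryl triflate at sulfur to return the phenol.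

Step 8
Reactants: 15 3,5-bis(methoxymethoxy)-4-methyl-2-[(3S)-4-methylpent-1-yn-3-yl]phenol; 16 ethyl (3R)-3-hydroxy-3-phenylpropanoate
Product: 17 ethyl (3S)-3-{3,5-bis(methoxymethoxy)-4-methyl-2-[(3S)-4-methylpent-1-yn-3-yl]phenoxy}-3-phenylpropanoate
Conditions: PPh3, i-PrO2CN=NCO2i-Pr, toluene, 0 °C to rt
Reagents that add atoms: none
Why: in this Mitsunobu etherification the phenol displaces the activated benzylic alcohol by SN2 with inversion, so the R alcohol becomes the S aryl ether that is C2 of the flavanone.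

Step 9
Reactants: 17 ethyl (3S)-3-{3,5-bis(methoxymethoxy)-4-methyl-2-[(3S)-4-methylpent-1-yn-3-yl]phenoxy}-3-phenylpropanoate
Product: 18 (3S)-3-{3,5-bis(methoxymethoxy)-4-methyl-2-[(3S)-4-methylpent-1-yn-3-yl]phenoxy}-3-phenylpropanoic acid
Conditions: LiOH, THF/H2O, 0 °C; then 1 M HCl to pH 4
Reagents that add atoms: lithium hydroxide [Li+].[OH-]
Why: saponification at low temperature, where hydroxide attack at the ester carbonyl is faster than β-elimination of the aryloxide, should give the acid with the acetal groups and both stereocentres intact.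

Step 10
Reactants: 18 (3S)-3-{3,5-bis(methoxymethoxy)-4-methyl-2-[(3S)-4-methylpent-1-yn-3-yl]phenoxy}-3-phenylpropanoic acid
Product: 20 (2S)-5,7-dihydroxy-6-methyl-8-[(3S)-4-methylpent-1-yn-3-yl]-2-phenyl-2,3-dihydro-4H-chromen-4-one, via bis(methoxymethyl) flavanone 19 (not isolated)
Conditions: (CF3CO)2O, CH2Cl2, 0 °C; then MeOH, 3 M HCl, 45 °C
Reagents that add atoms: none
Why: the mixed trifluoroacetic anhydride acylates the only free ring position, ortho to the ether oxygen and activated by three oxygen substituents, which closes the pyranone ring by intramolecular Friedel–Crafts acylation without breaking the C2–O bond, and methanolic HCl then removes both methoxymethyl groups and any trifluoroacetate esters.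

Step 11
Reactants: 20 (2S)-5,7-dihydroxy-6-methyl-8-[(3S)-4-methylpent-1-yn-3-yl]-2-phenyl-2,3-dihydro-4H-chromen-4-one
Product: 21 (2S)-4,5,7-tris(tert-butyldimethylsilyloxy)-6-methyl-8-[(3S)-4-methylpent-1-yn-3-yl]-2-phenyl-2H-chromene
Conditions: t-BuMe2SiOTf (4 equiv), Et3N (6 equiv), CH2Cl2, −78 to 0 °C
Reagents that add atoms: tert-butyldimethylsilyl trifluoromethanesulfonate CC(C)(C)[Si](C)(C)OS(=O)(=O)C(F)(F)F
Why: the silyl triflate with Et3N silylates both phenols and converts the ketone, by O-silylation and loss of a C3 proton (soft enolisation), into its silyl enol ether, which removes the only protons more acidic than the alkyne C–H and blocks base-induced opening of the pyranone ring.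

Step 12
Reactants: 21 (2S)-4,5,7-tris(tert-butyldimethylsilyloxy)-6-methyl-8-[(3S)-4-methylpent-1-yn-3-yl]-2-phenyl-2H-chromene
Product: 24 (2S)-4,5,7-tris(tert-butyldimethylsilyloxy)-6-methyl-8-[(3S)-4-methyl-1-(triisopropylsilyloxy)pent-1-yn-3-yl]-2-phenyl-2H-chromene, via lithium acetylide 22 (not isolated), via lithium ynolate 23 (not isolated)
Conditions: n-BuLi (1.05 equiv), THF, −78 °C; t-BuOOLi (from t-BuOOH and LiN(SiMe3)2, THF, −78 °C), −78 to 0 °C; i-Pr3SiOTf, −78 to 0 °C
Reagents that add atoms: n-butyllithium [Li]CCCC (lithium of 22 and 23); tert-butyl hydroperoxide CC(C)(C)OO; triisopropylsilyl trifluoromethanesulfonate CC(C)[Si](C(C)C)(C(C)C)OS(=O)(=O)C(F)(F)F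
Why: the lithium acetylide is oxidised at carbon by the electrophilic oxygen of lithium tert-butyl peroxide to the lithium ynolate, which the bulky silyl triflate traps at oxygen (acetylide oxidation to an ynolate and O-silylation to a siloxyalkyne).

Step 13
Reactants: 24 (2S)-4,5,7-tris(tert-butyldimethylsilyloxy)-6-methyl-8-[(3S)-4-methyl-1-(triisopropylsilyloxy)pent-1-yn-3-yl]-2-phenyl-2H-chromene; 6 3-methoxy-2,4,4-trimethylcyclobut-2-en-1-one
Product: 28 5-methoxy-4,6,6-trimethyl-3-(triisopropylsilyloxy)-2-{(1R)-2-methyl-1-[(2S)-4,5,7-tris(tert-butyldimethylsilyloxy)-6-methyl-2-phenyl-2H-chromen-8-yl]propyl}cyclohexa-2,4-dien-1-one, via vinylketene 25 (not isolated), via alkenylcyclobutenone 26 (not isolated), via dienylketene 27 (not isolated)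
Conditions: 6 (3 equiv), toluene (0.5 M, degassed), 80 °C then 110 °C, sealed tube, dark
Reagents that add atoms: none
Why: Proposed new method: heating opens cyclobutenone 6 by 4π electrocyclic ring opening to vinylketene 25, whose ketene C=C adds to siloxyalkyne 24 in a [2+2] cycloaddition (the nucleophilic alkyne carbon that bears the side chain bonds to the ketene carbonyl carbon), and the alkenylcyclobutenone 26 opens again to dienylketene 27, which closes by thermal disrotatory 6π electrocyclisation between the ketene carbon and the C(CH3)2 terminus to cyclohexa-2,4-dienone 28. The closest known reaction is the Danheiser benzannulation of cyclobutenones with siloxyalkynes, in which the same cascade ends in tautomerisation to a resorcinol silyl ether, whereas here the new sp3 ring carbon is quaternary and the dienone is the end point. The six-membered ring is closed in the 6π step, with four ring carbons from 6 and two from the alkyne, which places OMe, CH3, OSi, side chain and C=O around the ring in the order of the target, so no separate O-methylation is needed. No lasting stereocentre is made, since the quaternary carbon of 26 is lost on ring opening and the methine and C2 are spectators under neutral conditions. The step needs the regiochemistry of the [2+2] addition, which the polarisation of the O-silyl ynol ether secures, and trapping of 25 by this strongly nucleophilic alkyne faster than the [1,5]-hydrogen shift from its cis-methyl group, which high concentration and a threefold excess of 6 favour; the two ring-opening modes of 26 interconvert through reclosure, so material is funnelled through the dienylketene geometry that can cyclise.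

Step 14
Reactants: 28 5-methoxy-4,6,6-trimethyl-3-(triisopropylsilyloxy)-2-{(1R)-2-methyl-1-[(2S)-4,5,7-tris(tert-butyldimethylsilyloxy)-6-methyl-2-phenyl-2H-chromen-8-yl]propyl}cyclohexa-2,4-dien-1-one
Product: 29 (2S)-5,7-dihydroxy-8-[(1R)-1-(2-hydroxy-4-methoxy-3,3,5-trimethyl-6-oxocyclohexa-1,4-dien-1-yl)-2-methylpropyl]-6-methyl-2-phenyl-2,3-dihydro-4H-chromen-4-one
Conditions: n-Bu4NF (6 equiv), AcOH (6 equiv), THF, 0 °C to rt
Reagents that add atoms: none
Why: buffered fluoride cleaves the four Si–O bonds (fluoride desilylation), the silyl dienol ether giving the enolised β-diketone of the target and the silyl enol ether being protonated at C3 to the flavanone ketone without a free enolate that could open the pyranone ring.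

**Compound list**

1 | 2-chloro-1,1-dimethoxyethane | COC(CCl)OC | starting material
2 | sodium methoxyacetylide (not isolated) | [Na+].[C-]#COC | intermediate
3 | 1-methoxyprop-1-yne | CC#COC | intermediate
4 | 2-methylpropanoyl chloride | CC(C)C(Cl)=O | starting material
5 | dimethylketene (not isolated) | CC(C)=C=O | intermediate
6 | 3-methoxy-2,4,4-trimethylcyclobut-2-en-1-one | COC1=C(C)C(=O)C1(C)C | intermediate
7 | 2-methylbenzene-1,3-diol | Cc1c(O)cccc1O | starting material
8 | 1,3-bis(methoxymethoxy)-2-methylbenzene | COCOc1cccc(OCOC)c1C | intermediate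
9 | 2-[3,5-bis(methoxymethoxy)-4-methylphenyl]-4,4,5,5-tetramethyl-1,3,2-dioxaborolane (not isolated) | COCOc1cc(B2OC(C)(C)C(C)(C)O2)cc(OCOC)c1C | intermediate
10 | 3,5-bis(methoxymethoxy)-4-methylphenol | COCOc1cc(O)cc(OCOC)c1C | intermediate
11 | (E)-4-methylpent-2-enal | CC(C)/C=C/C=O | starting material
12 | (4R)-5,7-bis(methoxymethoxy)-6-methyl-4-(propan-2-yl)-3,4-dihydro-2H-chromen-2-ol (anomers) | OC1C[C@H](C(C)C)c2c(O1)cc(OCOC)c(C)c2OCOC | intermediate
13 | 3,5-bis(methoxymethoxy)-4-methyl-2-[(3S)-4-methyl-1-(trifluoromethylsulfonyloxy)pent-1-en-3-yl]phenyl trifluoromethanesulfonate (E/Z) | FC(F)(F)S(=O)(=O)OC=C[C@@H](c1c(OS(=O)(=O)C(F)(F)F)cc(OCOC)c(C)c1OCOC)C(C)C | intermediate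
14 | 3,5-bis(methoxymethoxy)-4-methyl-2-[(3S)-4-methylpent-1-yn-3-yl]phenyl trifluoromethanesulfonate (not isolated) | C#C[C@@H](c1c(OS(=O)(=O)C(F)(F)F)cc(OCOC)c(C)c1OCOC)C(C)C | intermediate
15 | 3,5-bis(methoxymethoxy)-4-methyl-2-[(3S)-4-methylpent-1-yn-3-yl]phenol | C#C[C@@H](c1c(O)cc(OCOC)c(C)c1OCOC)C(C)C | intermediate
16 | ethyl (3R)-3-hydroxy-3-phenylpropanoate | CCOC(=O)C[C@@H](O)c1ccccc1 | starting material
17 | ethyl (3S)-3-{3,5-bis(methoxymethoxy)-4-methyl-2-[(3S)-4-methylpent-1-yn-3-yl]phenoxy}-3-phenylpropanoate | CCOC(=O)C[C@H](Oc1cc(OCOC)c(C)c(OCOC)c1[C@H](C#C)C(C)C)c1ccccc1 | intermediate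
18 | (3S)-3-{3,5-bis(methoxymethoxy)-4-methyl-2-[(3S)-4-methylpent-1-yn-3-yl]phenoxy}-3-phenylpropanoic acid | OC(=O)C[C@H](Oc1cc(OCOC)c(C)c(OCOC)c1[C@H](C#C)C(C)C)c1ccccc1 | intermediate
19 | (2S)-5,7-bis(methoxymethoxy)-6-methyl-8-[(3S)-4-methylpent-1-yn-3-yl]-2-phenyl-2,3-dihydro-4H-chromen-4-one (not isolated) | C#C[C@@H](c1c(OCOC)c(C)c(OCOC)c2c1O[C@H](c1ccccc1)CC2=O)C(C)C | intermediate
20 | (2S)-5,7-dihydroxy-6-methyl-8-[(3S)-4-methylpent-1-yn-3-yl]-2-phenyl-2,3-dihydro-4H-chromen-4-one | C#C[C@@H](c1c(O)c(C)c(O)c2c1O[C@H](c1ccccc1)CC2=O)C(C)C | intermediate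
21 | (2S)-4,5,7-tris(tert-butyldimethylsilyloxy)-6-methyl-8-[(3S)-4-methylpent-1-yn-3-yl]-2-phenyl-2H-chromene | C#C[C@@H](c1c(O[Si](C)(C)C(C)(C)C)c(C)c(O[Si](C)(C)C(C)(C)C)c2c1O[C@H](c1ccccc1)C=C2O[Si](C)(C)C(C)(C)C)C(C)C | intermediate
22 | lithium acetylide of 21 (not isolated) | [Li+].[C-]#C[C@@H](c1c(O[Si](C)(C)C(C)(C)C)c(C)c(O[Si](C)(C)C(C)(C)C)c2c1O[C@H](c1ccccc1)C=C2O[Si](C)(C)C(C)(C)C)C(C)C | intermediate
23 | lithium ynolate derived from 22 (not isolated) | [Li+].[O-]C#C[C@@H](c1c(O[Si](C)(C)C(C)(C)C)c(C)c(O[Si](C)(C)C(C)(C)C)c2c1O[C@H](c1ccccc1)C=C2O[Si](C)(C)C(C)(C)C)C(C)C | intermediate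
24 | (2S)-4,5,7-tris(tert-butyldimethylsilyloxy)-6-methyl-8-[(3S)-4-methyl-1-(triisopropylsilyloxy)pent-1-yn-3-yl]-2-phenyl-2H-chromene | CC(C)[Si](C(C)C)(C(C)C)OC#C[C@@H](c1c(O[Si](C)(C)C(C)(C)C)c(C)c(O[Si](C)(C)C(C)(C)C)c2c1O[C@H](c1ccccc1)C=C2O[Si](C)(C)C(C)(C)C)C(C)C | intermediate
25 | 3-methoxy-2,4-dimethylpenta-1,3-dien-1-one, the vinylketene from 6 (not isolated) | COC(=C(C)C)C(C)=C=O | intermediate
26 | 4-(1-methoxy-2-methylprop-1-enyl)-4-methyl-3-(triisopropylsilyloxy)cyclobut-2-en-1-one carrying the (1R)-2-methyl-1-(chromenyl)propyl group of 28 at C2 (epimers at C4; not isolated) | COC(=C(C)C)C1(C)C(=O)C([C@@H](c2c(O[Si](C)(C)C(C)(C)C)c(C)c(O[Si](C)(C)C(C)(C)C)c3c2O[C@H](c2ccccc2)C=C3O[Si](C)(C)C(C)(C)C)C(C)C)=C1O[Si](C(C)C)(C(C)C)C(C)C | intermediate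
27 | 5-methoxy-4,6-dimethyl-3-(triisopropylsilyloxy)hepta-1,3,5-trien-1-one carrying the (1R)-2-methyl-1-(chromenyl)propyl group of 28 at C2 (not isolated) | O=C=C([C@@H](c1c(O[Si](C)(C)C(C)(C)C)c(C)c(O[Si](C)(C)C(C)(C)C)c2c1O[C@H](c1ccccc1)C=C2O[Si](C)(C)C(C)(C)C)C(C)C)C(O[Si](C(C)C)(C(C)C)C(C)C)=C(C)C(OC)=C(C)C | intermediate
28 | 5-methoxy-4,6,6-trimethyl-3-(triisopropylsilyloxy)-2-{(1R)-2-methyl-1-[(2S)-4,5,7-tris(tert-butyldimethylsilyloxy)-6-methyl-2-phenyl-2H-chromen-8-yl]propyl}cyclohexa-2,4-dien-1-one | COC1=C(C)C(O[Si](C(C)C)(C(C)C)C(C)C)=C([C@@H](c2c(O[Si](C)(C)C(C)(C)C)c(C)c(O[Si](C)(C)C(C)(C)C)c3c2O[C@H](c2ccccc2)C=C3O[Si](C)(C)C(C)(C)C)C(C)C)C(=O)C1(C)C | intermediate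
29 | (2S)-5,7-dihydroxy-8-[(1R)-1-(2-hydroxy-4-methoxy-3,3,5-trimethyl-6-oxocyclohexa-1,4-dien-1-yl)-2-methylpropyl]-6-methyl-2-phenyl-2,3-dihydro-4H-chromen-4-one | COC1=C(C)C(=O)C([C@@H](c2c(O)c(C)c(O)c3c2O[C@H](c2ccccc2)CC3=O)C(C)C)=C(O)C1(C)C | target

**Count and risks**

Total step count: 14. Longest linear sequence: 12 steps (steps 3 to 14); steps 1 and 2 make the cyclobutenone fragment.

Steps most likely to fail:

1. Step 13 (carries the label "Proposed new method:"). What may go wrong:
- the vinylketene may be lost by [1,5]-hydrogen shift from its cis-methyl group, or by dimerisation, before it meets the alkyne;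
- silicon may shift thermally from oxygen to carbon in the siloxyalkyne, giving a silylketene;
- C2 may slowly erode through reversible electrocyclic opening of the 4-silyloxy-2H-chromene at the temperature needed.

Fallback with known reactions, setting out from 24 and coming back at 28: 24 would be heated (toluene, 80 °C) with 3-methoxy-2,4-dimethylcyclobut-2-en-1-one F1, itself made from propanoyl chloride, Et3N and 3 by the ketene–alkyne [2+2] cycloaddition used in step 2. This is the ordinary, aromatising Danheiser benzannulation and should give the fully substituted phenol 3-methoxy-2,4-dimethyl-5-(triisopropylsilyloxy)-6-[2-methyl-1-(chromenyl)propyl]phenol F2 (methine configured as in 28). A cyclobutenone with a hydrogen at C4 opens at lower temperature, and its vinylketene has no cis-methyl group. Alkylative dearomatisation of the lithium phenoxide of F2 (LiN(SiMe3)2, MeI, toluene) at the methyl-bearing ortho carbon, the less hindered of the two ortho carbons, should then add the second methyl group and give 28.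

2. Step 8. What may go wrong: β-elimination of the activated β-hydroxy ester to ethyl cinnamate outrunning substitution by the hindered phenol, or partial ionisation at the benzylic carbon that erodes the inversion.

Fallback, setting out from 15 and coming back at 19: 15 would be C-silylated at the alkyne (EtMgBr 2.2 equiv, Me3SiCl, aqueous work-up) to 3,5-bis(methoxymethoxy)-4-methyl-2-[(3R)-4-methyl-1-(trimethylsilyl)pent-1-yn-3-yl]phenol F3. Directed ortho-lithiation (n-BuLi 2.2 equiv, TMEDA, THF, 0 °C) and acylation with N-methoxy-N-methylacetamide should give the 2-hydroxyacetophenone F4. Me2NCH(OMe)2 (90 °C) would convert it into the enaminone F5, which should cyclise on brief warming in AcOH to the chromone F6. Rhodium-catalysed asymmetric 1,4-addition of PhB(OH)2 ([RhOH(cod)]2, the enantiomer of the electron-poor bisphosphine MeO-F12-BIPHEP that gives the 2S product, toluene/H2O) should give the (2S)-flavanone F7 under catalyst control. AgNO3 (cat.) in aqueous acetone would remove the alkynyl silyl group to give 19, which the methanolic HCl stage of step 10 converts into 20.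

3. Step 7. What may go wrong: sulfonyl transfer to the base returning the aldehyde instead of elimination, or base-promoted alkyne-to-allene isomerisation that would erase the propargylic stereocentre.

Fallback, setting out from 12 and coming back at 15: 12 would be dehydrated (MsCl, Et3N, CH2Cl2) to (4S)-5,7-bis(methoxymethoxy)-6-methyl-4-(propan-2-yl)-4H-chromene F8. Lemieux–Johnson cleavage of its enol ether double bond (OsO4 cat., NaIO4, 2,6-lutidine, dioxane/H2O) should give 3,5-bis(methoxymethoxy)-4-methyl-2-[(2R)-3-methyl-1-oxobutan-2-yl]phenyl formate F9. Methanolysis (K2CO3, MeOH, 0 °C) should give (3R)-4,6-bis(methoxymethoxy)-5-methyl-3-(propan-2-yl)-2,3-dihydro-1-benzofuran-2-ol F10, in which the lactol form shields the α-aryl aldehyde from enolisation. Seyferth–Gilbert homologation with dimethyl (1-diazo-2-oxopropyl)phosphonate (K2CO3, MeOH) should then give 15 directly with the phenol free.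

Further compounds
F1 | step 13 | 3-methoxy-2,4-dimethylcyclobut-2-en-1-one | COC1=C(C)C(=O)C1C
F2 | step 13 | 3-methoxy-2,4-dimethyl-5-(triisopropylsilyloxy)-6-{2-methyl-1-[(2S)-4,5,7-tris(tert-butyldimethylsilyloxy)-6-methyl-2-phenyl-2H-chromen-8-yl]propyl}phenol (methine as in 28) | COc1c(C)c(O)c([C@@H](c2c(O[Si](C)(C)C(C)(C)C)c(C)c(O[Si](C)(C)C(C)(C)C)c3c2O[C@H](c2ccccc2)C=C3O[Si](C)(C)C(C)(C)C)C(C)C)c(O[Si](C(C)C)(C(C)C)C(C)C)c1C
F3 | step 8 | 3,5-bis(methoxymethoxy)-4-methyl-2-[(3R)-4-methyl-1-(trimethylsilyl)pent-1-yn-3-yl]phenol | C[Si](C)(C)C#C[C@@H](c1c(O)cc(OCOC)c(C)c1OCOC)C(C)C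
F4 | step 8 | 1-{2-hydroxy-4,6-bis(methoxymethoxy)-5-methyl-3-[(3R)-4-methyl-1-(trimethylsilyl)pent-1-yn-3-yl]phenyl}ethan-1-one | CC(=O)c1c(O)c([C@H](C#C[Si](C)(C)C)C(C)C)c(OCOC)c(C)c1OCOC
F5 | step 8 | (E)-3-(dimethylamino)-1-{2-hydroxy-4,6-bis(methoxymethoxy)-5-methyl-3-[(3R)-4-methyl-1-(trimethylsilyl)pent-1-yn-3-yl]phenyl}prop-2-en-1-one | CN(C)/C=C/C(=O)c1c(O)c([C@H](C#C[Si](C)(C)C)C(C)C)c(OCOC)c(C)c1OCOC
F6 | step 8 | 5,7-bis(methoxymethoxy)-6-methyl-8-[(3R)-4-methyl-1-(trimethylsilyl)pent-1-yn-3-yl]-4H-chromen-4-one | C[Si](C)(C)C#C[C@@H](c1c(OCOC)c(C)c(OCOC)c2c(=O)ccoc12)C(C)C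
F7 | step 8 | (2S)-5,7-bis(methoxymethoxy)-6-methyl-8-[(3R)-4-methyl-1-(trimethylsilyl)pent-1-yn-3-yl]-2-phenyl-2,3-dihydro-4H-chromen-4-one | C[Si](C)(C)C#C[C@@H](c1c(OCOC)c(C)c(OCOC)c2c1O[C@H](c1ccccc1)CC2=O)C(C)C
F8 | step 7 | (4S)-5,7-bis(methoxymethoxy)-6-methyl-4-(propan-2-yl)-4H-chromene | CC(C)[C@H]1C=COc2cc(OCOC)c(C)c(OCOC)c21
F9 | step 7 | 3,5-bis(methoxymethoxy)-4-methyl-2-[(2R)-3-methyl-1-oxobutan-2-yl]phenyl formate | O=COc1cc(OCOC)c(C)c(OCOC)c1[C@H](C=O)C(C)C
F10 | step 7 | (3R)-4,6-bis(methoxymethoxy)-5-methyl-3-(propan-2-yl)-2,3-dihydro-1-benzofuran-2-ol | OC1Oc2cc(OCOC)c(C)c(OCOC)c2[C@H]1C(C)C
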